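**Strategy.** The route rests on cutting the bond between the benzylic carbinol carbon C7 (on the guaiacyl ring) and C8, the carbon that carries the syringyl-type aryl ether oxygen and C9. C8 is therefore the α-carbon of an aryloxyacetic acid with C9 as latent carboxyl, and C7 comes from a non-enolisable aryl aldehyde. A magnesium-catalysed, auxiliary-controlled anti-aldol of O-benzylvanillin with an (S)-N-(aryloxyacetyl)oxazolidinone joins the halves and sets the erythro C7/C8 pair in one operation. The imide's aryl ring carries bromine as a placeholder for the flavanone C ring, which is added afterwards by rhodium-catalysed asymmetric 1,4-arylation of a chromone, since its C4 ketone would not survive the imide reduction.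

Key step: step 2

**Remarks on the chemistry**
- Numbering: C7 = ArCH(OH), C8 = CH(OAr), C9 = CH2OH of the glycerol chain; O1, C2, C3, C4 for the flavanone. The target is 7R,8S (erythro, which is the anti-aldol relationship) and 2S.
- Assumption: the (S)-configured biaryl bisphosphine in step 6 is taken to deliver 2S by the quadrant model known for Rh/(S)-biaryl bisphosphines and cyclic enones; the ligand antipode would be used if the sense on chromones were the opposite.

**Step 1**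
Reactants: 1 4-bromo-2,6-dimethoxyphenol; 2 (S)-4-benzyl-3-(chloroacetyl)oxazolidin-2-one
Product: 3 (S)-4-benzyl-3-[(4-bromo-2,6-dimethoxyphenoxy)acetyl]oxazolidin-2-one
Conditions: K2CO3 (1.5 equiv), NaI (10 mol%), acetone, rt
Reagents that add atoms: none
Why: Williamson etherification, in which the potassium phenoxide displaces chloride (via the iodide formed in situ, Finkelstein catalysis) at the activated α-carbon of the imide faster than it attacks the imide carbonyl, and the auxiliary stereocentre is not involved.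

**Step 2**
Reactants: 3 (S)-4-benzyl-3-[(4-bromo-2,6-dimethoxyphenoxy)acetyl]oxazolidin-2-one; 4 4-(benzyloxy)-3-methoxybenzaldehyde (O-benzylvanillin, 1.2 equiv)
Product: 5 (4S)-4-benzyl-3-[(2R,3R)-3-[4-(benzyloxy)-3-methoxyphenyl]-2-(4-bromo-2,6-dimethoxyphenoxy)-3-[(trimethylsilyl)oxy]propanoyl]oxazolidin-2-one
Conditions: MgCl2 (20 mol%), NaSbF6 (30 mol%), Et3N (2 equiv), TMSCl (1.5 equiv), EtOAc, 23 °C; filtration through Et3N-deactivated silica
Reagents that add atoms: chlorotrimethylsilane, C[Si](C)(C)Cl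
Why: MgCl2 binds both imide carbonyls of 3, so Et3N can deprotonate the doubly activated C8–H2 (soft enolisation) to a chelated (Z)-magnesium enolate, which adds reversibly to the aldehyde carbon of 4 (the future C7); TMSCl traps the magnesium aldolate as silyl ether 5, releasing Mg(II) for turnover and making the addition irreversible. The closest known reaction type is the magnesium halide-catalysed direct anti-aldol of chiral N-acyloxazolidinones with aromatic aldehydes (Evans), here run on an α-aryloxyacetyl imide. No ring is closed. C8 is controlled by the auxiliary, because in the chelated enolate the C4-benzyl group blocks one face and the aldehyde should enter anti to it (the face used in enolate alkylations); C7 is controlled by the boat-like transition state that gives the anti relationship, so the (2R,3R)-adduct, i.e. the 7R,8S (erythro) pattern, is expected. The step needs anti over syn selectivity and a single enolate face, which the fixed Z-geometry and chelation of the imide enolate and the non-enolisable aldehyde should secure, while the aryl bromide and benzyl ether are inert. The electron-rich aldehyde is the slow partner, hence NaSbF6 as halide scavenger and a small excess of 4.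

**Step 3**
Reactants: 5 (4S)-4-benzyl-3-[(2R,3R)-3-[4-(benzyloxy)-3-methoxyphenyl]-2-(4-bromo-2,6-dimethoxyphenoxy)-3-[(trimethylsilyl)oxy]propanoyl]oxazolidin-2-one
Product: 7 (1R,2S)-1-[4-(benzyloxy)-3-methoxyphenyl]-2-(4-bromo-2,6-dimethoxyphenoxy)propane-1,3-diol, via C7-O-TMS primary alcohol 6 (not isolated)
Conditions: LiBH4 (2.5 equiv), MeOH (1 equiv), THF/Et2O, 0 °C; then K2CO3, MeOH, rt
Reagents that add atoms: none
Why: Reductive removal of the oxazolidinone (LiBH4 attacks the exocyclic imide carbonyl and takes it down to the C9 primary alcohol) is standard for silylated aldol adducts and spares the aryl bromide and benzyl ether, and the mild basic methanolysis then removes the TMS group without exposing the electron-rich benzylic carbinol C7 to acid, so neither stereocentre is touched.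

**Step 4**
Reactants: 7 (1R,2S)-1-[4-(benzyloxy)-3-methoxyphenyl]-2-(4-bromo-2,6-dimethoxyphenoxy)propane-1,3-diol
Product: 8 [4-{[(1R,2S)-1-[4-(benzyloxy)-3-methoxyphenyl]-1,3-dihydroxypropan-2-yl]oxy}-3,5-dimethoxyphenyl]boronic acid
Conditions: B2(OH)4 (1.5 equiv), XPhos Pd G2 (2 mol%), XPhos (4 mol%), KOAc (3 equiv), EtOH, 80 °C
Reagents that add atoms: tetrahydroxydiboron, OB(O)B(O)O
Why: Pd(0)/XPhos-catalysed Miyaura borylation with tetrahydroxydiboron converts the unhindered, electron-rich aryl bromide directly into the boronic acid under weakly basic conditions (KOAc in ethanol) that tolerate the free diol and cannot epimerise C7 or C8.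

**Step 5**
Reactants: 9 1-[2,4-bis(benzyloxy)-6-hydroxyphenyl]ethan-1-one
Product: 11 5,7-bis(benzyloxy)-4H-chromen-4-one, via enaminone 10 (not isolated)
Conditions: DMF-DMA (2 equiv), toluene, 100 °C; then conc. HCl, CH2Cl2, rt
Reagents that add atoms: N,N-dimethylformamide dimethyl acetal, COC(OC)N(C)C
Why: Enaminone route to chromones, in which the acetyl CH3 condenses with the formamide acetal and acid then promotes addition of the free ortho-hydroxyl to the β-carbon and loss of dimethylamine to close the pyranone ring (6-endo addition–elimination), the benzyl ethers being stable to the brief acid treatment.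

**Step 6**
Reactants: 8 [4-{[(1R,2S)-1-[4-(benzyloxy)-3-methoxyphenyl]-1,3-dihydroxypropan-2-yl]oxy}-3,5-dimethoxyphenyl]boronic acid; 11 5,7-bis(benzyloxy)-4H-chromen-4-one (1.5 equiv)
Product: 12 (2S)-5,7-bis(benzyloxy)-2-[4-{[(1R,2S)-1-[4-(benzyloxy)-3-methoxyphenyl]-1,3-dihydroxypropan-2-yl]oxy}-3,5-dimethoxyphenyl]-2,3-dihydro-4H-chromen-4-one
Conditions: [Rh(OH)(cod)]2 (2.5 mol%), (S)-MeO-F12-BIPHEP [(S)-2,2'-bis{bis(3,4,5-trifluorophenyl)phosphino}-6,6'-dimethoxybiphenyl, 5.5 mol%], 1,4-dioxane/H2O (10:1), 40 °C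
Reagents that add atoms: none
Why: Rhodium(I)-catalysed asymmetric 1,4-addition of an arylboronic acid to a chromone (Hayashi–Miyaura type, with the electron-poor biaryl bisphosphine developed for chromones), in which the aryl–Rh species carbometallates C2=C3 on the enone face selected by the ligand, setting C2 as S under catalyst control, and the oxa-π-allyl rhodium is protonated by water under base-free conditions, so the flavanone ring cannot open and the free hydroxyls are tolerated.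

**Step 7**
Reactants: 12 (2S)-5,7-bis(benzyloxy)-2-[4-{[(1R,2S)-1-[4-(benzyloxy)-3-methoxyphenyl]-1,3-dihydroxypropan-2-yl]oxy}-3,5-dimethoxyphenyl]-2,3-dihydro-4H-chromen-4-one
Product: 13 (2S)-2-[4-{[(1R,2S)-1,3-dihydroxy-1-(4-hydroxy-3-methoxyphenyl)propan-2-yl]oxy}-3,5-dimethoxyphenyl]-5,7-dihydroxy-2,3-dihydro-4H-chromen-4-one (CNP0318401.1)
Conditions: H2 (1 atm), 10% Pd/C, EtOAc/MeOH (1:1), rt, stopped at full conversion
Reagents that add atoms: none
Why: Catalytic hydrogenolysis cleaves the three aryl benzyl ethers under neutral conditions much faster than the benzylic C7–OH, the C2–O1 bond or the C4 ketone react, so all three stereocentres should survive and the target is released without acid or base.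

**Compound list**
1 | 4-bromo-2,6-dimethoxyphenol | COc1cc(Br)cc(OC)c1O | starting material
2 | (S)-4-benzyl-3-(chloroacetyl)oxazolidin-2-one | O=C(CCl)N1[C@@H](Cc2ccccc2)COC1=O | starting material
3 | (S)-4-benzyl-3-[(4-bromo-2,6-dimethoxyphenoxy)acetyl]oxazolidin-2-one | COc1cc(Br)cc(OC)c1OCC(=O)N1[C@@H](Cc2ccccc2)COC1=O | intermediate
4 | 4-(benzyloxy)-3-methoxybenzaldehyde | COc1cc(C=O)ccc1OCc1ccccc1 | starting material
5 | (4S)-4-benzyl-3-[(2R,3R)-3-[4-(benzyloxy)-3-methoxyphenyl]-2-(4-bromo-2,6-dimethoxyphenoxy)-3-[(trimethylsilyl)oxy]propanoyl]oxazolidin-2-one | COc1cc([C@@H](O[Si](C)(C)C)[C@@H](Oc2c(OC)cc(Br)cc2OC)C(=O)N2[C@@H](Cc3ccccc3)COC2=O)ccc1OCc1ccccc1 | intermediate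
6 | (2S,3R)-3-[4-(benzyloxy)-3-methoxyphenyl]-2-(4-bromo-2,6-dimethoxyphenoxy)-3-[(trimethylsilyl)oxy]propan-1-ol | COc1cc([C@@H](O[Si](C)(C)C)[C@H](CO)Oc2c(OC)cc(Br)cc2OC)ccc1OCc1ccccc1 | intermediate (not isolated)
7 | (1R,2S)-1-[4-(benzyloxy)-3-methoxyphenyl]-2-(4-bromo-2,6-dimethoxyphenoxy)propane-1,3-diol | COc1cc([C@@H](O)[C@H](CO)Oc2c(OC)cc(Br)cc2OC)ccc1OCc1ccccc1 | intermediate
8 | [4-{[(1R,2S)-1-[4-(benzyloxy)-3-methoxyphenyl]-1,3-dihydroxypropan-2-yl]oxy}-3,5-dimethoxyphenyl]boronic acid | COc1cc([C@@H](O)[C@H](CO)Oc2c(OC)cc(B(O)O)cc2OC)ccc1OCc1ccccc1 | intermediate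
9 | 1-[2,4-bis(benzyloxy)-6-hydroxyphenyl]ethan-1-one | CC(=O)c1c(O)cc(OCc2ccccc2)cc1OCc1ccccc1 | starting material
10 | (E)-1-[2,4-bis(benzyloxy)-6-hydroxyphenyl]-3-(dimethylamino)prop-2-en-1-one | CN(C)/C=C/C(=O)c1c(O)cc(OCc2ccccc2)cc1OCc1ccccc1 | intermediate (not isolated)
11 | 5,7-bis(benzyloxy)-4H-chromen-4-one | O=c1ccoc2cc(OCc3ccccc3)cc(OCc3ccccc3)c12 | intermediate
12 | (2S)-5,7-bis(benzyloxy)-2-[4-{[(1R,2S)-1-[4-(benzyloxy)-3-methoxyphenyl]-1,3-dihydroxypropan-2-yl]oxy}-3,5-dimethoxyphenyl]-2,3-dihydro-4H-chromen-4-one | COc1cc([C@@H](O)[C@H](CO)Oc2c(OC)cc([C@@H]3CC(=O)c4c(OCc5ccccc5)cc(OCc5ccccc5)cc4O3)cc2OC)ccc1OCc1ccccc1 | intermediate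
13 | (2S)-2-[4-{[(1R,2S)-1,3-dihydroxy-1-(4-hydroxy-3-methoxyphenyl)propan-2-yl]oxy}-3,5-dimethoxyphenyl]-5,7-dihydroxy-2,3-dihydro-4H-chromen-4-one | COc1cc([C@@H](O)[C@H](CO)Oc2c(OC)cc([C@@H]3CC(=O)c4c(O)cc(O)cc4O3)cc2OC)ccc1O | target

**Step count:** 7 steps in total. Longest linear sequence: 6 steps (steps 1, 2, 3, 4, 6, 7); step 5 is a one-step side branch.

**Steps most likely to fail**

1. Step 2 (key aldol). The α-aryloxy oxygen may compete for magnesium and erode anti/syn or facial control, or turnover may stall with the electron-rich aldehyde. The fallback sets out from 1 and returns at 7. Compound 1 would be alkylated with commercial (R)-4-benzyl-3-(chloroacetyl)oxazolidin-2-one under the step 1 conditions to give the enantiomeric imide (R)-4-benzyl-3-[(4-bromo-2,6-dimethoxyphenoxy)acetyl]oxazolidin-2-one F1. An Evans boron aldol (Bu2BOTf, iPr2NEt, CH2Cl2, −78 to 0 °C, then 4; buffered H2O2 work-up) should give the syn adduct (4R)-4-benzyl-3-[(2R,3S)-3-[4-(benzyloxy)-3-methoxyphenyl]-2-(4-bromo-2,6-dimethoxyphenoxy)-3-hydroxypropanoyl]oxazolidin-2-one F2. LiBH4 reduction would give the threo diol (1S,2S)-1-[4-(benzyloxy)-3-methoxyphenyl]-2-(4-bromo-2,6-dimethoxyphenoxy)propane-1,3-diol F3. Selective acylation of the primary hydroxyl (PivCl, pyridine, 0 °C) would give (2S,3S)-3-[4-(benzyloxy)-3-methoxyphenyl]-2-(4-bromo-2,6-dimethoxyphenoxy)-3-hydroxypropyl pivalate F4. Mitsunobu inversion at C7 (4-nitrobenzoic acid, PPh3, DIAD, THF, 0 °C) would give (1R,2S)-1-[4-(benzyloxy)-3-methoxyphenyl]-2-(4-bromo-2,6-dimethoxyphenoxy)-3-(pivaloyloxy)propyl 4-nitrobenzoate F5, and NaOMe/MeOH would remove both esters to give 7.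

2. Step 6 (asymmetric 1,4-arylation). Protodeboronation of the electron-rich boronic acid may outrun carborhodation of the deactivated 5,7-dialkoxychromone, or facial control at C2 may be insufficient. The fallback sets out from 7 and returns at 12. Suzuki vinylation of 7 (potassium vinyltrifluoroborate, PdCl2(dppf), Et3N, n-PrOH, 90 °C) would give (1R,2S)-1-[4-(benzyloxy)-3-methoxyphenyl]-2-(4-ethenyl-2,6-dimethoxyphenoxy)propane-1,3-diol F6. Lemieux–Johnson cleavage (cat. OsO4, NaIO4, 2,6-lutidine, dioxane/H2O) would give 4-{[(1R,2S)-1-[4-(benzyloxy)-3-methoxyphenyl]-1,3-dihydroxypropan-2-yl]oxy}-3,5-dimethoxybenzaldehyde F7. Claisen–Schmidt condensation with 9 (KOH, EtOH, rt) would give the 2'-hydroxychalcone (E)-1-[2,4-bis(benzyloxy)-6-hydroxyphenyl]-3-[4-{[(1R,2S)-1-[4-(benzyloxy)-3-methoxyphenyl]-1,3-dihydroxypropan-2-yl]oxy}-3,5-dimethoxyphenyl]prop-2-en-1-one F8. Oxa-Michael cyclisation (NaOAc, EtOH, reflux) would give 12 together with its C2 epimer, the (2R)-flavanone F9. The two would be separated by preparative HPLC on a chiral stationary phase, and F9 would be recycled by base-mediated ring opening back to F8.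

3. Step 4 (borylation). The free 1,3-diol may inhibit the catalyst or form oligomeric boronates, and boron may be lost by protodeboronation during isolation of the polar boronic acid. The fallback installs boron from the start; it sets out from 2 and returns at 8. Commercial 2,6-dimethoxy-4-(4,4,5,5-tetramethyl-1,3,2-dioxaborolan-2-yl)phenol would be alkylated with 2 as in step 1 to give (S)-4-benzyl-3-{[2,6-dimethoxy-4-(4,4,5,5-tetramethyl-1,3,2-dioxaborolan-2-yl)phenoxy]acetyl}oxazolidin-2-one F10. The magnesium anti-aldol with 4 as in step 2 would give the silylated adduct (4S)-4-benzyl-3-[(2R,3R)-3-[4-(benzyloxy)-3-methoxyphenyl]-2-[2,6-dimethoxy-4-(4,4,5,5-tetramethyl-1,3,2-dioxaborolan-2-yl)phenoxy]-3-[(trimethylsilyl)oxy]propanoyl]oxazolidin-2-one F11. LiBH4 at 0 °C followed by K2CO3/MeOH, as in step 3, would give the pinacol boronate diol (1R,2S)-1-[4-(benzyloxy)-3-methoxyphenyl]-2-[2,6-dimethoxy-4-(4,4,5,5-tetramethyl-1,3,2-dioxaborolan-2-yl)phenoxy]propane-1,3-diol F12. Oxidative removal of pinacol (NaIO4, NH4OAc, acetone/H2O, rt) would give 8.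

**Further compounds**
F1 | step 2 | (R)-4-benzyl-3-[(4-bromo-2,6-dimethoxyphenoxy)acetyl]oxazolidin-2-one | COc1cc(Br)cc(OC)c1OCC(=O)N1[C@H](Cc2ccccc2)COC1=O
F2 | step 2 | (4R)-4-benzyl-3-[(2R,3S)-3-[4-(benzyloxy)-3-methoxyphenyl]-2-(4-bromo-2,6-dimethoxyphenoxy)-3-hydroxypropanoyl]oxazolidin-2-one | COc1cc([C@H](O)[C@@H](Oc2c(OC)cc(Br)cc2OC)C(=O)N2[C@H](Cc3ccccc3)COC2=O)ccc1OCc1ccccc1
F3 | step 2 | (1S,2S)-1-[4-(benzyloxy)-3-methoxyphenyl]-2-(4-bromo-2,6-dimethoxyphenoxy)propane-1,3-diol | COc1cc([C@H](O)[C@H](CO)Oc2c(OC)cc(Br)cc2OC)ccc1OCc1ccccc1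
F4 | step 2 | (2S,3S)-3-[4-(benzyloxy)-3-methoxyphenyl]-2-(4-bromo-2,6-dimethoxyphenoxy)-3-hydroxypropyl pivalate | COc1cc([C@H](O)[C@H](COC(=O)C(C)(C)C)Oc2c(OC)cc(Br)cc2OC)ccc1OCc1ccccc1
F5 | step 2 | (1R,2S)-1-[4-(benzyloxy)-3-methoxyphenyl]-2-(4-bromo-2,6-dimethoxyphenoxy)-3-(pivaloyloxy)propyl 4-nitrobenzoate | COc1cc([C@@H](OC(=O)c2ccc(cc2)[N+](=O)[O-])[C@H](COC(=O)C(C)(C)C)Oc2c(OC)cc(Br)cc2OC)ccc1OCc1ccccc1
F6 | step 6 | (1R,2S)-1-[4-(benzyloxy)-3-methoxyphenyl]-2-(4-ethenyl-2,6-dimethoxyphenoxy)propane-1,3-diol | COc1cc([C@@H](O)[C@H](CO)Oc2c(OC)cc(C=C)cc2OC)ccc1OCc1ccccc1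
F7 | step 6 | 4-{[(1R,2S)-1-[4-(benzyloxy)-3-methoxyphenyl]-1,3-dihydroxypropan-2-yl]oxy}-3,5-dimethoxybenzaldehyde | COc1cc([C@@H](O)[C@H](CO)Oc2c(OC)cc(C=O)cc2OC)ccc1OCc1ccccc1
F8 | step 6 | (E)-1-[2,4-bis(benzyloxy)-6-hydroxyphenyl]-3-[4-{[(1R,2S)-1-[4-(benzyloxy)-3-methoxyphenyl]-1,3-dihydroxypropan-2-yl]oxy}-3,5-dimethoxyphenyl]prop-2-en-1-one | COc1cc([C@@H](O)[C@H](CO)Oc2c(OC)cc(/C=C/C(=O)c3c(O)cc(OCc4ccccc4)cc3OCc3ccccc3)cc2OC)ccc1OCc1ccccc1
F9 | step 6 | (2R)-5,7-bis(benzyloxy)-2-[4-{[(1R,2S)-1-[4-(benzyloxy)-3-methoxyphenyl]-1,3-dihydroxypropan-2-yl]oxy}-3,5-dimethoxyphenyl]-2,3-dihydro-4H-chromen-4-one | COc1cc([C@@H](O)[C@H](CO)Oc2c(OC)cc([C@H]3CC(=O)c4c(OCc5ccccc5)cc(OCc5ccccc5)cc4O3)cc2OC)ccc1OCc1ccccc1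
F10 | step 4 | (S)-4-benzyl-3-{[2,6-dimethoxy-4-(4,4,5,5-tetramethyl-1,3,2-dioxaborolan-2-yl)phenoxy]acetyl}oxazolidin-2-one | COc1cc(B2OC(C)(C)C(C)(C)O2)cc(OC)c1OCC(=O)N1[C@@H](Cc2ccccc2)COC1=O
F11 | step 4 | (4S)-4-benzyl-3-[(2R,3R)-3-[4-(benzyloxy)-3-methoxyphenyl]-2-[2,6-dimethoxy-4-(4,4,5,5-tetramethyl-1,3,2-dioxaborolan-2-yl)phenoxy]-3-[(trimethylsilyl)oxy]propanoyl]oxazolidin-2-one | COc1cc([C@@H](O[Si](C)(C)C)[C@@H](Oc2c(OC)cc(B3OC(C)(C)C(C)(C)O3)cc2OC)C(=O)N2[C@@H](Cc3ccccc3)COC2=O)ccc1OCc1ccccc1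
F12 | step 4 | (1R,2S)-1-[4-(benzyloxy)-3-methoxyphenyl]-2-[2,6-dimethoxy-4-(4,4,5,5-tetramethyl-1,3,2-dioxaborolan-2-yl)phenoxy]propane-1,3-diol | COc1cc([C@@H](O)[C@H](CO)Oc2c(OC)cc(B3OC(C)(C)C(C)(C)O3)cc2OC)ccc1OCc1ccccc1
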